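**Retrosynthetic overview**
1. The hydroquinone is unmasked last. A 2,6-dialkylphenol is para-oxygenated (phenol → p-quinone → hydroquinone) after one-step removal of the silyl ether and the acetonide.
2. Both C(sp2)–C(sp3) bonds flanking the diol (C7'–C8' and C9'–C10') are cut. C8'–C9' with both stereocentres is C2–C3 of L-tartaric acid, and its two carboxyl carbons leave as CO2.
3. Key step: the C2-symmetric bis(N-hydroxyphthalimide) ester of L-tartrate acetonide is mono-alkenylated under nickel catalysis. This breaks the symmetry and keeps C8' by anti capture on the dioxolane. A second decarboxylative alkenylation sets C9' the same way.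
4. Left alkenyl metal: mono-bromination of silylated 2,6-xylenol, coupling of the benzylic bromide with the alkenylalane from hepta-1,5-diyne (made from 1,5-hexadiyne), then hydrozirconation. Right alkenyl metal: carboalumination–iodination of 6-methylhept-5-en-1-yne.
5. No ring is built. The arene comes from 2,6-dimethylphenol, and the dioxolane comes with the tartrate and is removed at the end.

Assumption: side-chain atoms are numbered C1' (benzylic) to C16', and the phenol, quinone and hydroquinone stages are handled under argon unless O2 is the reagent.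

**Step 1**
Reactants: 1 2,6-dimethylphenol
Product: 2 tert-butyl(2,6-dimethylphenoxy)dimethylsilane
Conditions: TBSCl, imidazole, DMF, 40 °C
Reagents that add atoms: tert-butyldimethylsilyl chloride, CC(C)(C)[Si](C)(C)Cl
Why: Imidazole-promoted O-silylation masks the acidic phenol for the radical and organometallic steps, and the group is later removed together with the acetonide; no stereocentre is involved.

**Step 2**
Reactants: 2 tert-butyl(2,6-dimethylphenoxy)dimethylsilane
Product: 3 [2-(bromomethyl)-6-methylphenoxy](tert-butyl)dimethylsilane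
Conditions: NBS (0.95 equiv), AIBN (cat.), PhCF3, reflux
Reagents that add atoms: N-bromosuccinimide, O=C1CCC(=O)N1Br
Why: In this Wohl–Ziegler benzylic bromination the two methyl groups are equivalent, so a slight deficit of NBS gives mainly the monobromide with the 2,6-pattern fixed, radical substitution in a non-polar solvent outruns ring bromination of the silyl ether, and unreacted 2 is recycled.

**Step 3**
Reactants: 4 1,5-hexadiyne
Product: 6 hepta-1,5-diyne, via lithium hexa-1,5-diyn-1-ide 5 (not isolated)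
Conditions: n-BuLi (1.0 equiv), THF, −78 °C; MeI, −78 °C to rt; fractional distillation
Reagents that add atoms: methyl iodide, [CH3][I]
Why: This acetylide alkylation (SN2) follows statistical mono-deprotonation of a symmetric diyne, and the C6, C7 and C8 diynes have well-separated boiling points so they are parted by distillation.

**Step 4**
Reactants: 6 hepta-1,5-diyne; 3 [2-(bromomethyl)-6-methylphenoxy](tert-butyl)dimethylsilane
Product: 8 tert-butyldimethyl{2-methyl-6-[(2E)-3-methyloct-2-en-6-yn-1-yl]phenoxy}silane, via alkenylalane 7 (not isolated)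
Conditions: 6, Me3Al, Cp2ZrCl2 (20 mol %), CH2Cl2, 0 °C to rt; evaporate volatiles; 3, Pd(PPh3)4 (5 mol %), THF, rt
Reagents that add atoms: trimethylaluminium, C[Al](C)C
Why: Negishi zirconium-catalysed carboalumination adds Me and Al syn and far faster to the terminal than to the internal alkyne, which fixes E-C2'=C3', and the alkenylalane then couples with the benzylic bromide with retention under zerovalent palladium (Negishi alkenyl–benzyl cross-coupling).

**Step 5**
Reactants: 9 dimethyl (4R,5R)-2,2-dimethyl-1,3-dioxolane-4,5-dicarboxylate (from L-tartaric acid)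
Product: 10 (4R,5R)-2,2-dimethyl-1,3-dioxolane-4,5-dicarboxylic acid
Conditions: LiOH, THF/H2O, 0 °C to rt; then 1 M HCl, EtOAc extraction
Reagents that add atoms: lithium hydroxide, [Li+].[OH-]
Why: This is ester saponification, and because the trans-dioxolane is the thermodynamic isomer, any transient enolisation returns the same (4R,5R) configuration.

**Step 6**
Reactants: 10 (4R,5R)-2,2-dimethyl-1,3-dioxolane-4,5-dicarboxylic acid
Product: 11 bis(1,3-dioxoisoindolin-2-yl) (4R,5R)-2,2-dimethyl-1,3-dioxolane-4,5-dicarboxylate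
Conditions: N-hydroxyphthalimide (2.1 equiv), N,N'-diisopropylcarbodiimide (2.2 equiv), DMAP (cat.), CH2Cl2, rt
Reagents that add atoms: N-hydroxyphthalimide, O=C1c2ccccc2C(=O)N1O
Why: Steglich-type carbodiimide esterification gives the crystalline, still C2-symmetric bis redox-active ester without touching the stereocentres.

**Step 7**
Reactants: 8 tert-butyldimethyl{2-methyl-6-[(2E)-3-methyloct-2-en-6-yn-1-yl]phenoxy}silane; 11 bis(1,3-dioxoisoindolin-2-yl) (4R,5R)-2,2-dimethyl-1,3-dioxolane-4,5-dicarboxylate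
Product: 14 1,3-dioxoisoindolin-2-yl (4R,5S)-5-[(2E,6E)-8-{2-[(tert-butyldimethylsilyl)oxy]-3-methylphenyl}-6-methylocta-2,6-dien-2-yl]-2,2-dimethyl-1,3-dioxolane-4-carboxylate, via alkenylzirconocene chloride 12 (not isolated), via alkenylzinc chloride 13 (not isolated)
Conditions: 8, Cp2ZrHCl (1.5 equiv), THF, rt to 45 °C; ZnCl2 (1.5 equiv), 0 °C; then 11 (3 equiv), Ni(acac)2 (10 mol %), 2,2'-bipyridine (10 mol %), THF/DMF, rt; excess 11 recovered
Reagents that add atoms: none
Why: Proposed new method: syn hydrozirconation of the 2-alkyne under thermodynamic control places Zr next to the methyl group (about 9:1, E-alkenyl metal), Zr-to-Zn transmetalation feeds a nickel cycle in which single-electron reduction of one phthalimide ester of the threefold excess of C2-symmetric 11 releases CO2 and a dioxolan-4-yl radical, and this radical is captured by alkenylnickel on the face anti to the neighbouring substituent, so the symmetry is broken, C7'–C8' forms with net retention (trans-dioxolane, C8' = S) and the second ester survives because the zinc reagent is limiting; the closest known reaction type is the nickel-catalysed decarboxylative alkenylation of redox-active esters with alkenylzinc reagents, here extended to mono-coupling of a bis-ester.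

**Step 8**
Reactants: 15 5-bromo-2-methylpent-2-ene
Product: 16 6-methylhept-5-en-1-yne
Conditions: HC≡CLi·H2NCH2CH2NH2, DMSO, 0 °C to rt
Reagents that add atoms: lithium acetylide (ethylenediamine complex), [Li]C#C
Why: SN2 alkylation of lithium acetylide by an unhindered primary homoallylic bromide in a dipolar aprotic solvent.

**Step 9**
Reactants: 16 6-methylhept-5-en-1-yne
Product: 18 (1E)-1-iodo-2,6-dimethylhepta-1,5-diene, via alkenylalane 17 (not isolated)
Conditions: Me3Al, Cp2ZrCl2 (25 mol %), CH2Cl2, 0 °C to rt; I2, THF, −30 °C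
Reagents that add atoms: trimethylaluminium, C[Al](C)C; iodine, [I][I]
Why: Negishi carboalumination adds Me and Al syn across the terminal alkyne and iodinolysis proceeds with retention, which fixes the E geometry of the future C10'=C11' bond.

**Step 10**
Reactants: 18 (1E)-1-iodo-2,6-dimethylhepta-1,5-diene; 14 the mono redox-active ester from step 7
Product: 21 (4S,5S)-4-[(2E,6E)-8-{2-[(tert-butyldimethylsilyl)oxy]-3-methylphenyl}-6-methylocta-2,6-dien-2-yl]-5-[(1E)-2,6-dimethylhepta-1,5-dien-1-yl]-2,2-dimethyl-1,3-dioxolane, via alkenyllithium 19 (not isolated), via alkenylzinc chloride 20 (not isolated)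
Conditions: 18 (2.5 equiv), t-BuLi (5 equiv), Et2O, −78 °C; ZnCl2, THF, −78 °C to rt; then 14, Ni(acac)2 (10 mol %), 2,2'-bipyridine (10 mol %), THF/DMF, rt
Reagents that add atoms: none
Why: In this nickel-catalysed decarboxylative alkenylation of a redox-active ester, I/Li exchange and Li-to-Zn transmetalation retain the alkene geometry, the C9' radical on the rigid dioxolane is captured anti to the C8' alkenyl group to give the trans-(4S,5S) ring (C9' = S), and 3-exo attack on the fully substituted C7' is slow, so a 1,2-vinyl shift should not erode the ee.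

**Step 11**
Reactants: 21 the fully assembled silyl ether acetonide
Product: 22 2-[(2E,6E,8S,9S,10E)-8,9-dihydroxy-3,7,11,15-tetramethylhexadeca-2,6,10,14-tetraen-1-yl]-6-methylphenol
Conditions: aq HF (48 %), MeCN, 0 °C to rt, argon
Reagents that add atoms: none
Why: In this global deprotection fluoride cleaves the aryl Si–O bond and the aqueous acid hydrolyses the ketal through the oxocarbenium ion at the ketal carbon, so no C–O bond at C8' or C9' is broken and both configurations are retained.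

**Step 12**
Reactants: 22 2-[(2E,6E,8S,9S,10E)-8,9-dihydroxy-3,7,11,15-tetramethylhexadeca-2,6,10,14-tetraen-1-yl]-6-methylphenol
Product: 24 2-[(2E,6E,8S,9S,10E)-8,9-dihydroxy-3,7,11,15-tetramethylhexadeca-2,6,10,14-tetraen-1-yl]-6-methylbenzene-1,4-diol (CNP0197415.1), via quinone 23 (not isolated)
Conditions: O2 (1 atm), Co(salen) (10 mol %), DMF, rt; argon purge; aq Na2S2O4, Et2O, rt
Reagents that add atoms: dioxygen, O=O
Why: Cobalt–dioxygen oxidation of a 2,6-dialkylphenol is an oxidative dearomatisation that can only attack the free para position and gives the p-benzoquinone, dithionite reduction restores aromaticity as the hydroquinone, and isolated alkenes and the diol are inert to both reagents.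

**Compound list**
1 | 2,6-dimethylphenol | Cc1cccc(C)c1O | starting material
2 | tert-butyl(2,6-dimethylphenoxy)dimethylsilane | Cc1cccc(C)c1O[Si](C)(C)C(C)(C)C | intermediate
3 | [2-(bromomethyl)-6-methylphenoxy](tert-butyl)dimethylsilane | Cc1cccc(CBr)c1O[Si](C)(C)C(C)(C)C | intermediate
4 | 1,5-hexadiyne | C#CCCC#C | starting material
5 | lithium hexa-1,5-diyn-1-ide | [Li]C#CCCC#C | intermediate
6 | hepta-1,5-diyne | CC#CCCC#C | intermediate
7 | dimethyl[(1E)-2-methylhept-1-en-5-yn-1-yl]alane | CC#CCC/C(C)=C/[Al](C)C | intermediate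
8 | tert-butyldimethyl{2-methyl-6-[(2E)-3-methyloct-2-en-6-yn-1-yl]phenoxy}silane | CC#CCC/C(C)=C/Cc1cccc(C)c1O[Si](C)(C)C(C)(C)C | intermediate
9 | dimethyl (4R,5R)-2,2-dimethyl-1,3-dioxolane-4,5-dicarboxylate | COC(=O)[C@@H]1OC(C)(C)O[C@H]1C(=O)OC | starting material
10 | (4R,5R)-2,2-dimethyl-1,3-dioxolane-4,5-dicarboxylic acid | OC(=O)[C@@H]1OC(C)(C)O[C@H]1C(=O)O | intermediate
11 | bis(1,3-dioxoisoindolin-2-yl) (4R,5R)-2,2-dimethyl-1,3-dioxolane-4,5-dicarboxylate | O=C(ON1C(=O)c2ccccc2C1=O)[C@@H]1OC(C)(C)O[C@H]1C(=O)ON1C(=O)c2ccccc2C1=O | intermediate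
12 | chlorobis(cyclopentadienyl)[(2E,6E)-8-{2-[(tert-butyldimethylsilyl)oxy]-3-methylphenyl}-6-methylocta-2,6-dien-2-yl]zirconium | Cl[Zr](C1C=CC=C1)(C1C=CC=C1)/C(C)=C/CC/C(C)=C/Cc1cccc(C)c1O[Si](C)(C)C(C)(C)C | intermediate
13 | [(2E,6E)-8-{2-[(tert-butyldimethylsilyl)oxy]-3-methylphenyl}-6-methylocta-2,6-dien-2-yl]zinc chloride | Cl[Zn]/C(C)=C/CC/C(C)=C/Cc1cccc(C)c1O[Si](C)(C)C(C)(C)C | intermediate
14 | 1,3-dioxoisoindolin-2-yl (4R,5S)-5-[(2E,6E)-8-{2-[(tert-butyldimethylsilyl)oxy]-3-methylphenyl}-6-methylocta-2,6-dien-2-yl]-2,2-dimethyl-1,3-dioxolane-4-carboxylate (trans) | CC(C)(C)[Si](C)(C)Oc1c(C)cccc1C/C=C(C)/CC/C=C(C)/[C@@H]1OC(C)(C)O[C@H]1C(=O)ON1C(=O)c2ccccc2C1=O | intermediate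
15 | 5-bromo-2-methylpent-2-ene | CC(C)=CCCBr | starting material
16 | 6-methylhept-5-en-1-yne | CC(C)=CCCC#C | intermediate
17 | [(1E)-2,6-dimethylhepta-1,5-dien-1-yl]dimethylalane | CC(C)=CCC/C(C)=C/[Al](C)C | intermediate
18 | (1E)-1-iodo-2,6-dimethylhepta-1,5-diene | CC(C)=CCC/C(C)=C/I | intermediate
19 | [(1E)-2,6-dimethylhepta-1,5-dien-1-yl]lithium | CC(C)=CCC/C(C)=C/[Li] | intermediate
20 | [(1E)-2,6-dimethylhepta-1,5-dien-1-yl]zinc chloride | CC(C)=CCC/C(C)=C/[Zn]Cl | intermediate
21 | (4S,5S)-4-[(2E,6E)-8-{2-[(tert-butyldimethylsilyl)oxy]-3-methylphenyl}-6-methylocta-2,6-dien-2-yl]-5-[(1E)-2,6-dimethylhepta-1,5-dien-1-yl]-2,2-dimethyl-1,3-dioxolane (trans) | CC(C)(C)[Si](C)(C)Oc1c(C)cccc1C/C=C(C)/CC/C=C(C)/[C@@H]1OC(C)(C)O[C@H]1/C=C(C)/CCC=C(C)C | intermediate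
22 | 2-[(2E,6E,8S,9S,10E)-8,9-dihydroxy-3,7,11,15-tetramethylhexadeca-2,6,10,14-tetraen-1-yl]-6-methylphenol | Cc1cccc(C/C=C(C)/CC/C=C(C)/[C@H](O)[C@@H](O)/C=C(C)/CCC=C(C)C)c1O | intermediate
23 | 2-[(2E,6E,8S,9S,10E)-8,9-dihydroxy-3,7,11,15-tetramethylhexadeca-2,6,10,14-tetraen-1-yl]-6-methylcyclohexa-2,5-diene-1,4-dione | CC1=CC(=O)C=C(C/C=C(C)/CC/C=C(C)/[C@H](O)[C@@H](O)/C=C(C)/CCC=C(C)C)C1=O | intermediate
24 | 2-[(2E,6E,8S,9S,10E)-8,9-dihydroxy-3,7,11,15-tetramethylhexadeca-2,6,10,14-tetraen-1-yl]-6-methylbenzene-1,4-diol | CC(C)=CCC/C(C)=C/[C@H](O)[C@@H](O)/C(C)=C/CC/C(C)=C/Cc1cc(O)cc(C)c1O | target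

**Total step count:** 12.
**Longest linear sequence:** 7 (steps 1, 2, 4, 7, 10, 11, 12).

**Three steps most likely to fail**

Step 7. The risks are over-coupling of the bis-ester, the in situ Zr-to-Zn hand-over, and the roughly 9:1 hydrozirconation regiochemistry. The fallback sets out from 9 and comes back at 14. It breaks the symmetry by hydrolysis instead of by the C–C coupling.
- One equivalent of KOH in MeOH turns 9 into the half-ester (4R,5R)-5-(methoxycarbonyl)-2,2-dimethyl-1,3-dioxolane-4-carboxylic acid F1.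
- N-Hydroxyphthalimide and N,N'-diisopropylcarbodiimide give the mixed diester 4-(1,3-dioxoisoindolin-2-yl) 5-methyl (4R,5R)-2,2-dimethyl-1,3-dioxolane-4,5-dicarboxylate F2.
- F2 is now the limiting partner for an excess of zinc reagent 13 under Ni(acac)2/2,2'-bipyridine. The product is methyl (4R,5S)-5-[(2E,6E)-8-{2-[(tert-butyldimethylsilyl)oxy]-3-methylphenyl}-6-methylocta-2,6-dien-2-yl]-2,2-dimethyl-1,3-dioxolane-4-carboxylate F3.
- Me3SnOH in 1,2-dichloroethane cleaves the methyl ester without touching the aryl silyl ether and gives the corresponding (4R,5S)-carboxylic acid F4.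
- Esterification of F4 with N-hydroxyphthalimide returns 14.

Step 10. The risks are hindered radical capture next to the α-methylalkenyl group, a lower trans:cis ratio, and a possible vinyl shift. The fallback sets out from 14 and comes back at 21. It keeps the carboxyl carbon as C10' and builds the alkene by polar chemistry.
- NaBH4 reduces the active ester to the primary alcohol [(4S,5S)-5-alkenyl-2,2-dimethyl-1,3-dioxolan-4-yl]methanol F5.
- Dess–Martin oxidation gives the (4R,5S)-dioxolane-4-carbaldehyde F6.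
- CBr4/PPh3 gives the (4S,5S)-4-(2,2-dibromoethenyl)dioxolane F7.
- Zinc dust with LiCl converts 15 into (4-methylpent-3-en-1-yl)zinc bromide F9.
- F9 replaces only the bromine trans to C9' under PdCl2(DPEphos) and gives the (4S,5S)-4-[(1Z)-2-bromo-6-methylhepta-1,5-dien-1-yl]dioxolane F8.
- Me2Zn with Pd(t-Bu3P)2 methylates the remaining C–Br bond with retention to give 21.

Step 12. The risks are side reactions of the ortho-allylphenoxyl radical and oxidation in the presence of the free bis-allylic diol. The acid sensitivity seen in step 11 is avoided by the same fallback. It sets out from 21 and comes back at 24, bypasses 22, and carries the diol masked through the redox events.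
- TBAF removes only the silyl group and gives the phenol acetonide 2-{(2E,6E)-7-[(4S,5S)-5-((1E)-2,6-dimethylhepta-1,5-dien-1-yl)-2,2-dimethyl-1,3-dioxolan-4-yl]-3-methylocta-2,6-dien-1-yl}-6-methylphenol F10.
- The nitroxyl radical salt (KSO3)2NO (Teuber oxidation, buffered water/acetone) gives the corresponding 1,4-benzoquinone acetonide F11.
- Na2S2O4 gives the hydroquinone acetonide F12.
- Warm aqueous acetic acid under argon hydrolyses the ketal to 24.

**Further compounds**
F1 | step 7 | (4R,5R)-5-(methoxycarbonyl)-2,2-dimethyl-1,3-dioxolane-4-carboxylic acid | COC(=O)[C@@H]1OC(C)(C)O[C@H]1C(=O)O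
F2 | step 7 | 4-(1,3-dioxoisoindolin-2-yl) 5-methyl (4R,5R)-2,2-dimethyl-1,3-dioxolane-4,5-dicarboxylate | COC(=O)[C@@H]1OC(C)(C)O[C@H]1C(=O)ON1C(=O)c2ccccc2C1=O
F3 | step 7 | methyl (4R,5S)-5-[(2E,6E)-8-{2-[(tert-butyldimethylsilyl)oxy]-3-methylphenyl}-6-methylocta-2,6-dien-2-yl]-2,2-dimethyl-1,3-dioxolane-4-carboxylate | COC(=O)[C@@H]1OC(C)(C)O[C@H]1/C(C)=C/CC/C(C)=C/Cc1cccc(C)c1O[Si](C)(C)C(C)(C)C
F4 | step 7 | (4R,5S)-5-[(2E,6E)-8-{2-[(tert-butyldimethylsilyl)oxy]-3-methylphenyl}-6-methylocta-2,6-dien-2-yl]-2,2-dimethyl-1,3-dioxolane-4-carboxylic acid | OC(=O)[C@@H]1OC(C)(C)O[C@H]1/C(C)=C/CC/C(C)=C/Cc1cccc(C)c1O[Si](C)(C)C(C)(C)C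
F5 | step 10 | {(4S,5S)-5-[(2E,6E)-8-{2-[(tert-butyldimethylsilyl)oxy]-3-methylphenyl}-6-methylocta-2,6-dien-2-yl]-2,2-dimethyl-1,3-dioxolan-4-yl}methanol | CC(C)(C)[Si](C)(C)Oc1c(C)cccc1C/C=C(C)/CC/C=C(C)/[C@@H]1OC(C)(C)O[C@H]1CO
F6 | step 10 | (4R,5S)-5-[(2E,6E)-8-{2-[(tert-butyldimethylsilyl)oxy]-3-methylphenyl}-6-methylocta-2,6-dien-2-yl]-2,2-dimethyl-1,3-dioxolane-4-carbaldehyde | CC(C)(C)[Si](C)(C)Oc1c(C)cccc1C/C=C(C)/CC/C=C(C)/[C@@H]1OC(C)(C)O[C@H]1C=O
F7 | step 10 | (4S,5S)-4-(2,2-dibromoethenyl)-5-[(2E,6E)-8-{2-[(tert-butyldimethylsilyl)oxy]-3-methylphenyl}-6-methylocta-2,6-dien-2-yl]-2,2-dimethyl-1,3-dioxolane | CC(C)(C)[Si](C)(C)Oc1c(C)cccc1C/C=C(C)/CC/C=C(C)/[C@@H]1OC(C)(C)O[C@H]1C=C(Br)Br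
F8 | step 10 | (4S,5S)-4-[(1Z)-2-bromo-6-methylhepta-1,5-dien-1-yl]-5-[(2E,6E)-8-{2-[(tert-butyldimethylsilyl)oxy]-3-methylphenyl}-6-methylocta-2,6-dien-2-yl]-2,2-dimethyl-1,3-dioxolane | CC(C)(C)[Si](C)(C)Oc1c(C)cccc1C/C=C(C)/CC/C=C(C)/[C@@H]1OC(C)(C)O[C@H]1/C=C(Br)/CCC=C(C)C
F9 | step 10 | (4-methylpent-3-en-1-yl)zinc bromide | Br[Zn]CCC=C(C)C
F10 | step 12 | 2-{(2E,6E)-7-[(4S,5S)-5-((1E)-2,6-dimethylhepta-1,5-dien-1-yl)-2,2-dimethyl-1,3-dioxolan-4-yl]-3-methylocta-2,6-dien-1-yl}-6-methylphenol | Cc1cccc(C/C=C(C)/CC/C=C(C)/[C@@H]2OC(C)(C)O[C@H]2/C=C(C)/CCC=C(C)C)c1O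
F11 | step 12 | 2-{(2E,6E)-7-[(4S,5S)-5-((1E)-2,6-dimethylhepta-1,5-dien-1-yl)-2,2-dimethyl-1,3-dioxolan-4-yl]-3-methylocta-2,6-dien-1-yl}-6-methylcyclohexa-2,5-diene-1,4-dione | CC1=CC(=O)C=C(C/C=C(C)/CC/C=C(C)/[C@@H]2OC(C)(C)O[C@H]2/C=C(C)/CCC=C(C)C)C1=O
F12 | step 12 | 2-{(2E,6E)-7-[(4S,5S)-5-((1E)-2,6-dimethylhepta-1,5-dien-1-yl)-2,2-dimethyl-1,3-dioxolan-4-yl]-3-methylocta-2,6-dien-1-yl}-6-methylbenzene-1,4-diol | Cc1cc(O)cc(C/C=C(C)/CC/C=C(C)/[C@@H]2OC(C)(C)O[C@H]2/C=C(C)/CCC=C(C)C)c1O
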